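**Plan**

- Retrosynthesis: the three phenols of the (2S)-flavanone are masked as MOM ethers and the C4 ketone is traced back to a C4 methyl ether of the same oxidation level; ring C is then cut at O1–C2 and C3–C4.
- Enabling feature: O1, C8a, C4a and C4 (ring A with its oxygen and benzylic carbon) make up an ortho-quinone methide heterodiene, and C2–C3 with the ring B aryl group on C2 is a styrene.
- Fragments: ring A salicylaldehyde 8 comes from resorcinol by MOM protection, two ortho-lithiations (prenylation, then formylation) and cleavage of the MOM group next to the aldehyde; ring B styrene 12 comes from 3-bromo-4,5-dihydroxybenzaldehyde by MOM protection, Stille prenylation and Wittig methylenation.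
- Ring formation: ring C, the only ring made, closes in step 8 by a chiral-acid-catalysed (4+2) cycloaddition of the 4-methoxy ortho-quinone methide with the styrene; solvolysis of the C4 ether, oxidation and MOM removal then give the target.
- Stereochemistry: C2 (S), the only stereocentre of the target, is set in the cycloaddition by the chiral counter-anion; the cis C4 centre formed with it is transient and is erased on oxidation.

Key step: step 8

Abbreviations: MOM = methoxymethyl; prenyl = 3-methylbut-2-en-1-yl; flavonoid numbering (O1, C2, C3, C4, C4a, C5–C8, C8a; ring B primed).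

Assumption: the sense of induction of the confined acid cannot be predicted with certainty; the enantiomer of the catalyst leading to the (2S) series is fixed in a first experiment, and the route is written for it.

**Route**

Step 1
Reactants: 1 resorcinol
Product: 2 1,3-bis(methoxymethoxy)benzene
Conditions: NaH, MOMCl, DMF, 0 °C → rt
Reagents that add atoms: chloromethyl methyl ether, COCCl
Why: Williamson-type O-alkylation of the bis-phenoxide with the reactive α-chloro ether should give the bis-MOM ether, whose acetal oxygens later direct both lithiations.

Step 2
Reactants: 2 1,3-bis(methoxymethoxy)benzene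
Product: 4 1,3-bis(methoxymethoxy)-2-prenylbenzene, via 2,6-bis(methoxymethoxy)phenyllithium 3 (not isolated)
Conditions: n-BuLi, THF, 0 °C → rt; then CuBr·SMe2 (10 mol%), prenyl bromide, −78 °C → rt
Reagents that add atoms: prenyl bromide (1-bromo-3-methylbut-2-ene), CC(C)=CCBr
Why: Directed ortho-metalation occurs at the position flanked by both MOM ethers, and copper-catalysed allylation of the aryllithium at the unhindered primary carbon of prenyl bromide should give the linear prenyl arene.

Step 3
Reactants: 4 1,3-bis(methoxymethoxy)-2-prenylbenzene
Product: 7 2,4-bis(methoxymethoxy)-3-prenylbenzaldehyde, via 2,4-bis(methoxymethoxy)-3-prenylphenyllithium 5 (not isolated), via lithium hemiaminal alkoxide 6 (not isolated)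
Conditions: n-BuLi, TMEDA, THF, 0 °C; DMF, 0 °C → rt; then H2O
Reagents that add atoms: N,N-dimethylformamide, CN(C)C=O
Why: A second directed ortho-metalation at the remaining ring position next to a MOM ether, followed by formylation of the aryllithium with DMF, should place the aldehyde para to one MOM ether and ortho to the other.

Step 4
Reactants: 7 2,4-bis(methoxymethoxy)-3-prenylbenzaldehyde
Product: 8 2-hydroxy-4-(methoxymethoxy)-3-prenylbenzaldehyde
Conditions: aq HCl (1 M, 1.5 equiv), MeOH, 0 °C → rt, stopped when 7 is consumed
Reagents that add atoms: none
Why: Acid-catalysed acetal transfer to methanol is fastest at the MOM ether ortho to the formyl group, whose cleavage is assisted by the carbonyl oxygen and gives a hydrogen-bonded phenol, an established selective deprotection of aryl MOM ethers next to a carbonyl group that should spare the remote MOM ether and the prenyl group.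

Step 5
Reactants: 9 3-bromo-4,5-dihydroxybenzaldehyde
Product: 10 3-bromo-4,5-bis(methoxymethoxy)benzaldehyde
Conditions: MOMCl, K2CO3, acetone, 0 °C → rt
Reagents that add atoms: chloromethyl methyl ether, COCCl
Why: O-alkylation of both catechol hydroxyl groups under mild carbonate conditions should protect the catechol without touching the aldehyde or the bromide.

Step 6
Reactants: 10 3-bromo-4,5-bis(methoxymethoxy)benzaldehyde
Product: 11 3,4-bis(methoxymethoxy)-5-prenylbenzaldehyde
Conditions: tributyl(3-methylbut-2-enyl)stannane, Pd(PPh3)4 (5 mol%), DMF, 100 °C
Reagents that add atoms: tributyl(3-methylbut-2-enyl)stannane, CC(C)=CC[Sn](CCCC)(CCCC)CCCC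
Why: Stille coupling (oxidative addition of zerovalent palladium to the aryl bromide, transmetalation, reductive elimination at the less hindered primary allyl terminus) should install the linear prenyl group while tolerating the aldehyde and the MOM ethers.

Step 7
Reactants: 11 3,4-bis(methoxymethoxy)-5-prenylbenzaldehyde
Product: 12 3,4-bis(methoxymethoxy)-5-prenylstyrene
Conditions: Ph3PCH3Br, KOt-Bu, THF, 0 °C → rt
Reagents that add atoms: methyltriphenylphosphonium bromide, C[P+](c1ccccc1)(c1ccccc1)c1ccccc1.[Br-]
Why: Wittig methylenation of the non-enolisable aryl aldehyde with the unstabilised ylide should give the styrene without affecting the prenyl alkene or the acetals.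

Step 8
Reactants: 8 2-hydroxy-4-(methoxymethoxy)-3-prenylbenzaldehyde; 12 3,4-bis(methoxymethoxy)-5-prenylstyrene
Product: 15 (2S,4S)-cis-4-methoxy-7-(methoxymethoxy)-2-[3,4-bis(methoxymethoxy)-5-prenylphenyl]-8-prenylchroman, via dimethyl acetal 13 (not isolated), via 4-methoxy ortho-quinone methide 14 (not isolated)
Conditions: HC(OMe)3 (1.5 equiv), confined imidodiphosphoric acid (3,3′-diaryl-BINOL-derived, 5 mol%, enantiomer chosen for the 2S configuration), CH2Cl2, −30 °C; Et3N quench
Reagents that add atoms: trimethyl orthoformate, COC(OC)OC
Why: Proposed new method: acid-catalysed exchange of 8 with the orthoformate gives acetal 13, which loses methanol to the 4-methoxy ortho-quinone methide 14 (an O-methyl oxocarbenium ion paired with the confined chiral anion); the closest known reaction types are the achiral acid-catalysed three-component hetero-Diels–Alder reaction of salicylaldehydes, orthoformates and alkenes and the confined-acid-catalysed asymmetric (4+2) cycloadditions of transient ortho-quinone methides, so only the intermolecular enantioselective combination with a styrene is new. The terminal carbon of styrene 12 attacks the electrophilic C4 while the phenolic oxygen closes on the developing benzylic cation at C2, a concerted but asynchronous inverse-electron-demand (4+2) cycloaddition that forms C3–C4 and O1–C2. Ring C, the only ring formed, closes as the six-membered ring of this cycloaddition, suprafacially on both partners (in the stepwise limit a 6-exo-trig capture of the para-oxygen-stabilised benzylic cation by the phenol oxygen). C2 is controlled by the chiral counter-anion, which shields one face of the bound heterodiene so that the styrene adds to the open face with its aryl group endo; C4 follows from the endo transition state as the 2,4-cis isomer and is erased in step 10. The step needs enantioface selectivity, regioselectivity and chemoselectivity for the styrene over the prenyl alkenes: the confined anion should provide the first, the polarisation of the para-oxygenated styrene (nucleophilic CH2 terminus, cation-stabilising aryl group) the second, and the higher nucleophilicity and lower steric demand of the conjugated monosubstituted vinyl group compared with the trisubstituted prenyl alkenes the third. Low temperature and the amine quench are chosen to keep the MOM acetals, the ortho-prenyl phenol and the acid-labile O1–C2 bond of the product intact.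

Step 9
Reactants: 15 (2S,4S)-cis-4-methoxyflavan tri-MOM ether
Product: 16 (2S)-7-(methoxymethoxy)-2-[3,4-bis(methoxymethoxy)-5-prenylphenyl]-8-prenylchroman-4-ol (mixture of C4 epimers)
Conditions: aq HCl (0.1 M), THF, 0 °C → rt; NaHCO3 quench
Reagents that add atoms: water, O
Why: SN1 solvolysis through the C4 cation stabilised by O1 (ortho) and the C7 oxygen (para), the reverse of the classical acid-catalysed methanolysis of flavan-4-ols, should exchange methoxy for hydroxyl in the large excess of water while the less labile aryl MOM ethers and C2 stay untouched; the C4 epimer ratio is of no consequence.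

Step 10
Reactants: 16 (2S)-flavan-4-ol tri-MOM ether
Product: 17 (2S)-7-(methoxymethoxy)-2-[3,4-bis(methoxymethoxy)-5-prenylphenyl]-8-prenylchroman-4-one
Conditions: Dess–Martin periodinane, NaHCO3, CH2Cl2, 0 °C → rt
Reagents that add atoms: none
Why: Dess–Martin oxidation of the secondary benzylic alcohol under buffered, non-basic conditions should give the flavanone without touching the prenyl alkenes or the MOM ethers and without opening ring C, so C2 is retained and both C4 epimers converge.

Step 11
Reactants: 17 (2S)-flavanone tri-MOM ether
Product: 18 (2S)-7-hydroxy-2-(3,4-dihydroxy-5-prenylphenyl)-8-prenylchroman-4-one (the target)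
Conditions: aq HCl (3 M), MeOH, 40 °C, stopped at full conversion
Reagents that add atoms: none
Why: Acid-catalysed transacetalisation of the three aryl MOM ethers to methanol is the standard final deprotection of prenylated flavanones; C2 should hold because flavanone racemisation runs through base-induced retro-oxa-Michael opening, and moderate temperature with short exposure should avoid cyclisation of the freed phenols onto the prenyl groups.

**Compound list**

1 | resorcinol | Oc1cccc(O)c1 | starting material
2 | 1,3-bis(methoxymethoxy)benzene | COCOc1cccc(OCOC)c1 | intermediate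
3 | 2,6-bis(methoxymethoxy)phenyllithium (not isolated) | [Li]c1c(OCOC)cccc1OCOC | intermediate
4 | 1,3-bis(methoxymethoxy)-2-prenylbenzene | COCOc1cccc(OCOC)c1CC=C(C)C | intermediate
5 | 2,4-bis(methoxymethoxy)-3-prenylphenyllithium (not isolated) | [Li]c1ccc(OCOC)c(CC=C(C)C)c1OCOC | intermediate
6 | lithium hemiaminal alkoxide from 5 and DMF (not isolated) | CN(C)C(O[Li])c1ccc(OCOC)c(CC=C(C)C)c1OCOC | intermediate
7 | 2,4-bis(methoxymethoxy)-3-prenylbenzaldehyde | O=Cc1ccc(OCOC)c(CC=C(C)C)c1OCOC | intermediate
8 | 2-hydroxy-4-(methoxymethoxy)-3-prenylbenzaldehyde | O=Cc1ccc(OCOC)c(CC=C(C)C)c1O | intermediate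
9 | 3-bromo-4,5-dihydroxybenzaldehyde | O=Cc1cc(O)c(O)c(Br)c1 | starting material
10 | 3-bromo-4,5-bis(methoxymethoxy)benzaldehyde | O=Cc1cc(Br)c(OCOC)c(OCOC)c1 | intermediate
11 | 3,4-bis(methoxymethoxy)-5-prenylbenzaldehyde | O=Cc1cc(CC=C(C)C)c(OCOC)c(OCOC)c1 | intermediate
12 | 3,4-bis(methoxymethoxy)-5-prenylstyrene | C=Cc1cc(CC=C(C)C)c(OCOC)c(OCOC)c1 | intermediate
13 | dimethyl acetal of 8 (not isolated) | COC(OC)c1ccc(OCOC)c(CC=C(C)C)c1O | intermediate
14 | 4-methoxy ortho-quinone methide: 6-(methoxymethylidene)-3-(methoxymethoxy)-2-prenylcyclohexa-2,4-dien-1-one (not isolated) | COC=C1C=CC(OCOC)=C(CC=C(C)C)C1=O | intermediate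
15 | (2S,4S)-cis-4-methoxy-7-(methoxymethoxy)-2-[3,4-bis(methoxymethoxy)-5-prenylphenyl]-8-prenylchroman | CC(C)=CCc1cc([C@@H]2C[C@H](OC)c3ccc(OCOC)c(CC=C(C)C)c3O2)cc(OCOC)c1OCOC | intermediate
16 | (2S)-7-(methoxymethoxy)-2-[3,4-bis(methoxymethoxy)-5-prenylphenyl]-8-prenylchroman-4-ol, C4 epimers | CC(C)=CCc1cc([C@@H]2CC(O)c3ccc(OCOC)c(CC=C(C)C)c3O2)cc(OCOC)c1OCOC | intermediate
17 | (2S)-7-(methoxymethoxy)-2-[3,4-bis(methoxymethoxy)-5-prenylphenyl]-8-prenylchroman-4-one | CC(C)=CCc1cc([C@@H]2CC(=O)c3ccc(OCOC)c(CC=C(C)C)c3O2)cc(OCOC)c1OCOC | intermediate
18 | (2S)-7-hydroxy-2-(3,4-dihydroxy-5-prenylphenyl)-8-prenylchroman-4-one | CC(C)=CCc1cc([C@@H]2CC(=O)c3ccc(O)c(CC=C(C)C)c3O2)cc(O)c1O | target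

**Step count**

Total step count: 11.
Longest linear sequence: 8 steps (steps 1, 2, 3, 4, 8, 9, 10, 11); the ring B branch (steps 5, 6, 7) joins at step 8.

**Steps most likely to fail**

1. Step 8 (proposed new method). The confined anion may discriminate the faces poorly with an intermolecular styrene partner. The prenyl alkenes may compete as 2π partners. The acid may strip MOM groups or cyclise the ortho-prenyl phenol. Reversible ionisation of O1–C2 in the product may erode the configuration at C2.
 Fallback, from 8 and 12 back to 17, using known chemistry: the same three-component cycloaddition with trimethyl orthoformate under an achiral acid (Sc(OTf)3 or TsOH, CH2Cl2, 0 °C), a known reaction type passing through 13 and 14, would give racemic cis-4-methoxyflavan tri-MOM ether F1. Solvolysis as in step 9 would give racemic flavan-4-ol tri-MOM ether F2, and Dess–Martin oxidation racemic flavanone tri-MOM ether F3. Kinetic resolution by asymmetric transfer hydrogenation with RuCl[(R,R)-TsDPEN](p-cymene) and HCO2H–Et3N, a known way to resolve racemic flavanones, is expected to reduce the (2R)-ketone to (2R,4R)-cis-flavan-4-ol tri-MOM ether F4. The unreacted (2S)-ketone is compound 17, where the route is rejoined.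

2. Step 9. The C4 cation may lose the C3 proton (E1) to give the flav-3-ene instead of being captured by water, or the acid may start to remove MOM groups before exchange is complete.
 Fallback, from 15 directly to 17: oxidation with DDQ in CH2Cl2–H2O at 0 °C. Hydride abstraction from the doubly activated C4–H bond gives the C4 methoxy oxocarbenium ion, water adds, and the hemiketal loses methanol to the ketone. This is the known oxidative cleavage of electron-rich benzylic ethers and the known C4-selective DDQ oxidation of flavans; it bypasses 16 and makes no new compound (entry F0).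

3. Step 3. Deprotonation may occur at the benzylic–allylic methylene flanked by the two MOM ethers instead of at the ring, leading to side-chain formylation or alkene migration, or ring lithiation may be incomplete.
 Fallback, from 4 back to 8: removal of both MOM groups (HCl, MeOH, rt) would give 2-prenylresorcinol F5. Magnesium-mediated ortho-formylation (MgCl2, Et3N, paraformaldehyde, MeCN, reflux; Casnati–Skattebøl conditions) would give 2,4-dihydroxy-3-prenylbenzaldehyde F6. Selective MOM protection of the non-chelated C4 hydroxyl (MOMCl 1.05 equiv, K2CO3, acetone, rt) returns to 8, bypassing 7 and step 4.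

**Further compounds**

F1 | step 8 | racemic (2RS,4RS)-cis-4-methoxy-7-(methoxymethoxy)-2-[3,4-bis(methoxymethoxy)-5-prenylphenyl]-8-prenylchroman (racemate, drawn without configuration) | CC(C)=CCc1cc(C2CC(OC)c3ccc(OCOC)c(CC=C(C)C)c3O2)cc(OCOC)c1OCOC
F2 | step 8 | racemic 7-(methoxymethoxy)-2-[3,4-bis(methoxymethoxy)-5-prenylphenyl]-8-prenylchroman-4-ol, C4 epimers (racemate, drawn without configuration) | CC(C)=CCc1cc(C2CC(O)c3ccc(OCOC)c(CC=C(C)C)c3O2)cc(OCOC)c1OCOC
F3 | step 8 | racemic 7-(methoxymethoxy)-2-[3,4-bis(methoxymethoxy)-5-prenylphenyl]-8-prenylchroman-4-one (racemate, drawn without configuration) | CC(C)=CCc1cc(C2CC(=O)c3ccc(OCOC)c(CC=C(C)C)c3O2)cc(OCOC)c1OCOC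
F4 | step 8 | (2R,4R)-cis-7-(methoxymethoxy)-2-[3,4-bis(methoxymethoxy)-5-prenylphenyl]-8-prenylchroman-4-ol | CC(C)=CCc1cc([C@H]2C[C@@H](O)c3ccc(OCOC)c(CC=C(C)C)c3O2)cc(OCOC)c1OCOC
F0 | step 9 | none | none
F5 | step 3 | 2-prenylresorcinol | CC(C)=CCc1c(O)cccc1O
F6 | step 3 | 2,4-dihydroxy-3-prenylbenzaldehyde | O=Cc1ccc(O)c(CC=C(C)C)c1O
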